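## Structural features

The target is an achiral, mirror-symmetric trimeric acylphloroglucinol: three hexasubstituted benzene rings in a row, ring A–CH2–ring B–CH2–ring C, with no stereocentre. Ring B carries hydroxyls at B2, B4 and B6, an isovaleryl group at B5, and the two methylene bridges at B1 and B3. Rings A and C are identical; numbered alike, each has OMe at C1, methyl at C2, OH at C3 and C5, the bridge at C4 and isovaleryl at C6. The fragile points are these: the doubly benzylic bridges between very electron-rich rings (retro-Friedel–Crafts cleavage in strong acid, exchange of aryl groups across the bridge when the free polyphenol meets base), seven oxidisable phenols, the C1 methyl ethers, which lie ortho to a ketone and are open to chelation-assisted cleavage by boron or aluminium halides, and three aryl ketones that can be over-reduced. The real difficulty is regiochemical: one of three oxygens on each terminal ring must be singled out as a methyl ether, and two identical arms must be attached to ring B without the statistical mixtures of a one-carbon bridging of phenols. The key step exploits the strict alternation on ring B of oxygen-bearing carbons (B2, B4, B6) and carbon-bearing carbons (B1, B3, B5): ring B is the head-to-tail trimer of three oxygenated alkynes B1≡B2, B3≡B4 and B5≡B6, the first two identical and already carrying the arms.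

## Logic of the disconnections

**21 to 20.** The five O–CH2Ph bonds are cut (C3–O and C5–O of both terminal rings, and B6–O). A neutral hydrogenolysis is the mildest possible last step for a base- and acid-sensitive heptaphenol, and it lets every earlier step run on capped phenols. The forward step must spare three aryl ketones and the diarylmethane links.

**20 to 19.** The two O–Si bonds at B2 and B4 are cut. These silyl groups are what the ring-forming step leaves on ring B. Taking them off before the hydrogenolysis means that fluoride never meets the free polyphenol. The forward step needs a buffered fluoride source.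

**19 to 18.** The two aryl–C(=O) bonds at C6 of rings A and C are cut. C6 is the only unsubstituted arene carbon and is activated by three oxygens, so the regiochemistry is forced. The gain is that the arm building block stays free of ketones, which would not survive ynolate chemistry. The demand is an acylation with no Lewis acid strong enough to strip benzyl ethers or break the bridges, run while all ring B oxygens are capped.

**18 to 9 + 9 + 17.** The bonds B6–B1, B2–B3 and B4–B5 are cut, so ring B falls into three alkynes. Two are the same compound, 9, which already contains a complete protected arm and its bridge carbon. The third, 17, brings the B5 acyl group and the B6 oxygen. This is the largest simplification of the route: both inter-ring links and the ring B ketone are in place before the ring exists. The forward step must give two-to-one cross-selectivity and head-to-tail orientation.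

**9 to 6.** The O–Si bond is cut and the alkyne carbon B1 is removed. In the forward sense a one-carbon carbenoid is inserted between the ester carbon of 6 and its arylmethyl group, and the resulting ynolate is silylated. The demand is that addition to the ester outruns enolisation of its benzylic protons.

**6 to 4 (through 5).** The bond between the benzylic CH2 and the carboxyl carbon is cut. This is a one-carbon homologation of an aldehyde to the ester oxidation level, and 5 is the masked acid. The demand is a condensation at a hindered, electron-rich aldehyde.

**4 to 3 to 2 to 1.** The two O–benzyl bonds are cut, then two O–methyl bonds are formally re-formed, then the ring–CHO bond is cut. The formyl group of 2 decides which two of three methoxy groups are exchanged for benzyl (those flanking it), so the methyl ether that survives is the one para to the future bridge, i.e. C1. Compound 1 already carries the C2 methyl, and its two free positions are equivalent, so no regiochemical question arises.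

**17 to 16 to 12 + 13, and 12 to 10 + 11.** The carbonyl is taken back to the carbinol, the carbinol C–C(alkyne) bond is cut to an alkoxyacetylide and aldehyde 13, and the acetylide is traced through 12 to alcohol 10 and the two-carbon chloroalkene 11. The demand is that the alkynyl ether is handled cold and without acid.

## Other disconnections considered

**Alternative 1:** The cut is C1–C2 and C5–C6 of a terminal ring, which falls into a four-carbon diene (C2 to C5, with the C2 methyl) and a two-carbon dienophile (C1, C6). The forward step would be a thermal Diels–Alder reaction of the diene A2 with the ynone A3, followed by loss of a silanol and desilylation on work-up to give the monomer A1.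
- In its favour: the polarity of both partners should place the methyl ether, the C-methyl and the acyl group correctly in one step (the nucleophilic methyl-bearing diene terminus joins the methoxy-bearing alkyne carbon). No protecting group is needed, and the reaction type is well established.
- Against it here: A1 is one ring only. Both methylene bridges to ring B would still have to be made by a one-carbon electrophilic coupling of different phenols, which is statistical (homo-coupling of A1 and over-bridging compete) and must succeed twice on the same ring. A3 is a reluctant dienophile because its methoxy group feeds electron density into the triple bond; A2 is hydrolytically labile and the ynol ether behind A3 is not a stock chemical.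
- Comparison, structure: the alternative builds a terminal ring and leaves the inter-ring bonds to an unselective step. The chosen plan builds ring B with both bridges attached and leaves only an acylation whose site is forced.
- Comparison, mechanism: both rely on the same push–pull polarisation of an alkoxy ynone. The alternative is thermal and precedented, and on precedent it is the better.
- Comparison, step economy: if the bridging could be made selective, the alternative would be the shorter by several steps and is the better on this count. On stereochemistry the two are equal, since neither has any to control.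

**Alternative 2:** The cut is C2–C3, C1–C6 and C3–C4 in both terminal rings. Heating the bis(cyclobutenone) A5 with excess 1-methoxypropyne A6 would open each four-membered ring to a vinylketene, which adds the alkyne, reopens and closes by six-electron electrocyclisation to give A4.
- In its favour: both terminal rings would form in one operation (six bonds, two rings). The regiochemistry of this benzannulation is fixed, with the methyl-bearing alkyne carbon bonding to the ketene carbon so that C2 methyl lies between the new C3 hydroxyl and the C1 methoxy. No metal is needed.
- Against it here: A4 carries no acyl group at all. Three isovaleryl groups (C6 of both terminal rings and B5) would have to be introduced afterwards, one of them at a position flanked by two benzyloxy groups, and the free C3 phenols would compete as O-nucleophiles. A5 is hard to reach (double C4-functionalisation of a 3-alkoxycyclobutenone with a ring B bis-electrophile) and forms as a diastereomer mixture. 3-Alkoxycyclobutenones open only at high temperature, where the volatile A6 needs a sealed vessel.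
- Comparison, structure: the alternative makes more bonds in its key step and is the better on that count. The chosen plan carries the ring B ketone through its key step and needs two late acylations instead of three, and is the better there.
- Comparison, mechanism: a pericyclic cascade of a known type against an untested metal-catalysed crossed trimerisation; the alternative is the better on precedent.
- Comparison, step economy: the preparation of A5 is estimated to be longer than that of 9 and 17 together, so the chosen plan should be shorter overall. Both end with the same hydrogenolysis and are equal there.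

**Alternative 3:** The cut is the C1–O bond and the C6–C(=O) bond of a terminal ring; no ring is built. Fluoride would generate the aryne across C1–C6 from the silylaryl triflate A8. The carboxylate oxygen of isovaleric acid A9 would add at C1, and the aryl anion at C6 would capture the acyl group through a four-membered intermediate that opens to the ortho-hydroxyaryl ketone A7.
- In its favour: one step would set the isovaleryl group and a unique free phenol at C1, exactly the oxygen to be methylated. The C5 benzyloxy group directs the nucleophile to the remote aryne carbon C1. Conditions are mild and the reaction type is known.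
- Against it here: simple O–H addition giving an aryl ester competes whenever the aryl anion is protonated, and the C2 methyl hinders attack at C1. A8 is a pentasubstituted arene whose preparation needs the same kind of regiocontrol that is the problem in the first place. A7 is again a monomer, so O-methylation of a chelated, hindered phenol, debenzylation and the statistical methylene bridging all remain.
- Comparison, structure: the alternative forms neither a ring nor an inter-ring bond and leaves the hardest part unsolved; the chosen plan is the better.
- Comparison, mechanism: known polar aryne chemistry; on precedent the alternative is the better. In its use of polarity matching for regiocontrol it is the equal of the chosen plan.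
- Comparison, step economy: the overall length is estimated to be about equal, but the alternative lacks the convergence of the chosen plan.

Key step: step 10

**Remarks on the chemistry**
- The B6 oxygen is carried as a benzyl ether, not as the ethyl ether that commercial ethoxyacetylene would give. An ethyl ether there could only be removed with boron or aluminium halides, which would first strip the four aryl benzyl ethers and, once the terminal ketones are in place, endanger the C1 methyl ethers. Benzyl leaves in the final hydrogenolysis and saves a separate dealkylation; the skeletons of the ynone and of the cyclotrimer are unchanged.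
- Phloroglucinaldehyde lacks the C2 methyl of the terminal rings and offers no selective way to add it. 2,4,6-Trimethoxytoluene has it, and its formyl derivative directs the methyl-to-benzyl exchange.
- The B2 and B4 silyl ethers are kept through the acylation of the terminal rings so that no ring B phenol can be O-acylated.
- Assumption: 2,4,6-trimethoxytoluene, benzyl alcohol, trichloroethylene, isovaleraldehyde and 1-(2,4,6-trihydroxyphenyl)-3-methylbutan-1-one (used only in one fallback) are taken as purchasable.

## Route

**Step 1**
Reactants: 1 2,4,6-trimethoxytoluene
Product: 2 2,4,6-trimethoxy-3-methylbenzaldehyde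
Conditions: POCl3, DMF, 0 °C to rt; then ice-water
Reagents that add atoms: N,N-dimethylformamide CN(C)C=O; water O
Why: Vilsmeier–Haack formylation; the two free ring positions of 1 are equivalent, so a single aldehyde should result, and the formyl group deactivates the ring against a second attack.

**Step 2**
Reactants: 2 2,4,6-trimethoxy-3-methylbenzaldehyde
Product: 3 2,6-dihydroxy-4-methoxy-3-methylbenzaldehyde
Conditions: AlCl3 (4 equiv), CH2Cl2, 0 °C to rt; then 1 M HCl
Reagents that add atoms: none
Why: Chelation-assisted ether cleavage; aluminium bound to the formyl oxygen delivers chloride only to the two flanking methoxy groups, while the para methoxy group (the future C1–OMe) has no such assistance and should stay.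

**Step 3**
Reactants: 3 2,6-dihydroxy-4-methoxy-3-methylbenzaldehyde
Product: 4 2,6-bis(benzyloxy)-4-methoxy-3-methylbenzaldehyde
Conditions: BnBr, K2CO3, n-Bu4NI (cat.), DMF, 60 °C
Reagents that add atoms: benzyl bromide BrCc1ccccc1
Why: Williamson etherification; both phenols are hydrogen-bonded to the formyl group and need a polar solvent and warming, and O-alkylation of these vinylogous acids is preferred over C-alkylation.

**Step 4**
Reactants: 4 2,6-bis(benzyloxy)-4-methoxy-3-methylbenzaldehyde
Product: 5 1,3-bis(benzyloxy)-5-methoxy-4-methyl-2-[2-(methylsulfanyl)-2-(methylsulfinyl)ethenyl]benzene (alkene geometry not controlled, racemic at sulfur)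
Conditions: MeS(O)CH2SMe, PhCH2NMe3OH (cat., 40% in MeOH), THF, reflux
Reagents that add atoms: methyl (methylthio)methyl sulfoxide CSCS(C)=O
Why: Knoevenagel-type condensation of the doubly sulfur-stabilised carbanion with the aldehyde and loss of water gives a ketene dithioacetal S-oxide, a masked arylacetic acid; alkene geometry and sulfur configuration are lost in step 5 and do not matter.

**Step 5**
Reactants: 5 1,3-bis(benzyloxy)-5-methoxy-4-methyl-2-[2-(methylsulfanyl)-2-(methylsulfinyl)ethenyl]benzene
Product: 6 ethyl [2,6-bis(benzyloxy)-4-methoxy-3-methylphenyl]acetate
Conditions: HCl (dry), EtOH, rt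
Reagents that add atoms: ethanol CCO
Why: Acid ethanolysis of the ketene dithioacetal S-oxide: protonation at the benzylic carbon, addition of ethanol and Pummerer-type loss of the sulfur groups unmask the ethyl ester; aryl benzyl and methyl ethers are stable to ethanolic HCl at room temperature.

**Step 6**
Reactants: 6 ethyl [2,6-bis(benzyloxy)-4-methoxy-3-methylphenyl]acetate
Product: 9 triisopropyl({3-[2,6-bis(benzyloxy)-4-methoxy-3-methylphenyl]prop-1-yn-1-yl}oxy)silane, via lithium dibromoenolate 7 (not isolated), via lithium ynolate 8 (not isolated)
Conditions: CH2Br2, lithium 2,2,6,6-tetramethylpiperidide, THF, −78 °C; 6 added slowly; LiN(SiMe3)2; n-BuLi, −78 to 0 °C; i-Pr3SiOTf, −78 °C to rt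
Reagents that add atoms: dibromomethane BrCBr; triisopropylsilyl trifluoromethanesulfonate CC(C)[Si](C(C)C)(C(C)C)OS(=O)(=O)C(F)(F)F
Why: Kowalski ester homologation stopped at the ynolate: addition of dibromomethyllithium to the ester, loss of ethoxide and deprotonation give 7, bromine–lithium exchange triggers a 1,2-shift of the arylmethyl group (Fritsch–Buttenberg–Wiechell type) to 8, and O-silylation with the bulky silyl triflate gives an isolable siloxyalkyne. The carbenoid is pre-formed cold and the ester added slowly so that addition can outrun enolisation of the arylacetate; benzyl ethers tolerate alkyllithiums at or below 0 °C.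

**Step 7**
Reactants: 10 benzyl alcohol; 11 trichloroethylene
Product: 12 benzyl (E)-1,2-dichlorovinyl ether
Conditions: KH, THF, 0 °C; then 11, −50 °C to rt
Reagents that add atoms: none
Why: Base-induced loss of HCl from trichloroethylene gives dichloroacetylene, to which the alkoxide adds in anti fashion to give the E-dichlorovinyl ether; this is the standard entry to alkynyl ethers of alcohols other than ethanol.

**Step 8**
Reactants: 12 benzyl (E)-1,2-dichlorovinyl ether; 13 isovaleraldehyde
Product: 16 1-(benzyloxy)-5-methylhex-1-yn-3-ol (racemic), via chloroethynyl ether 14 (not isolated), via lithium benzyloxyacetylide 15 (not isolated)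
Conditions: n-BuLi (2.2 equiv), THF, −78 to −40 °C; then 13, −78 °C; H2O
Reagents that add atoms: none
Why: n-BuLi removes the vinylic proton, chloride is eliminated to give 14, and chlorine–lithium exchange with the second equivalent gives the acetylide 15, which adds to the aldehyde; the carbinol centre forms racemic and is removed in step 9.

**Step 9**
Reactants: 16 1-(benzyloxy)-5-methylhex-1-yn-3-ol
Product: 17 1-(benzyloxy)-5-methylhex-1-yn-3-one
Conditions: MnO2 (activated, excess), CH2Cl2, 0 °C to rt
Reagents that add atoms: none
Why: Oxidation of a propargylic alcohol by MnO2 under neutral conditions, which avoids the acid-induced Meyer–Schuster rearrangement of alkoxyethynyl carbinols; 17 is kept cold and used at once because benzyl alkynyl ethers rearrange on heating and β-alkoxy ynones hydrate easily.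

**Step 10**
Reactants: 9 triisopropyl({3-[2,6-bis(benzyloxy)-4-methoxy-3-methylphenyl]prop-1-yn-1-yl}oxy)silane (two equivalents); 17 1-(benzyloxy)-5-methylhex-1-yn-3-one
Product: 18 1-[2-(benzyloxy)-3,5-bis{[2,6-bis(benzyloxy)-4-methoxy-3-methylphenyl]methyl}-4,6-bis(triisopropylsilyloxy)phenyl]-3-methylbutan-1-one
Conditions: [Rh(cod)2]BF4 (5 mol %), rac-BINAP (5 mol %), H2 then Ar (activation); 2,6-di-tert-butyl-4-methylpyridine (10 mol %), CH2Cl2, rt; 9 added over 8 h to catalyst and 17
Reagents that add atoms: none
Why: Proposed new method: oxidative coupling of one molecule of 9 with 17 on the cationic monovalent rhodium centre should join the nucleophilic arylmethyl-bearing carbon of 9 (B1) to the electrophilic benzyloxy-bearing carbon of 17 (B6) and give a rhodacyclopentadiene of trivalent rhodium with the siloxy carbon B2 and the acyl carbon B5 on the metal; a second molecule of 9 then inserts with its nucleophilic carbon B3 bonding to B2, and C–C reductive elimination between B4 and B5 releases the arene and the catalyst. The closest known reaction type is the rhodium/BINAP-catalysed [2+2+2] cross-cyclotrimerisation of two electron-rich alkynes with one electron-poor alkyne, and the closest polar analogy is the silver-promoted addition of siloxyalkynes through their β-carbon to unsaturated ketones. Ring B is closed as a six-membered carbocycle by reductive elimination from a seven-membered rhodacycle, all six ring atoms coming from three alkyne units (2 + 2 + 2). No stereocentre is formed, and the racemic ligand serves only to give a well-defined cationic complex. The step needs two-to-one cross-selectivity and head-to-tail orientation; both should follow from the polarity of the components, because each new bond (B6–B1, B2–B3, B4–B5) pairs a donor-substituted nucleophilic carbon with an acceptor carbon, and the acyl-bearing rhodacycle is electron-poor and should prefer electron-rich 9 over a second 17. Slow addition of 9 keeps its concentration low and disfavours its homotrimerisation, and the hindered pyridine removes traces of acid that would turn 9 into a ketenium ion. The acyl group of 17 ends at B5 and the two arms at B1 and B3, with no later functional-group change needed on the ring B carbons.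

**Step 11**
Reactants: 18 (product of step 10)
Product: 19 1-[2-(benzyloxy)-3,5-bis{[2,6-bis(benzyloxy)-4-methoxy-3-methyl-5-(3-methylbutanoyl)phenyl]methyl}-4,6-bis(triisopropylsilyloxy)phenyl]-3-methylbutan-1-one
Conditions: isovaleric acid (excess), (CF3CO)2O (mixed anhydride pre-formed), CH2Cl2, 0 °C to rt
Reagents that add atoms: isovaleric acid CC(C)CC(=O)O
Why: Friedel–Crafts acylation by the mixed trifluoroacetic anhydride; C6 of each terminal ring is the only free arene position and is ortho to OMe and OBn and para to OBn, while ring B is fully substituted and the benzyl phenyl rings are unactivated. No Lewis acid is present, so the benzyl and silyl ethers and the C1 methyl ethers should persist.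

**Step 12**
Reactants: 19 (product of step 11)
Product: 20 1-[2-(benzyloxy)-3,5-bis{[2,6-bis(benzyloxy)-4-methoxy-3-methyl-5-(3-methylbutanoyl)phenyl]methyl}-4,6-dihydroxyphenyl]-3-methylbutan-1-one
Conditions: n-Bu4NF, AcOH, THF, 0 °C
Reagents that add atoms: none
Why: Fluoride cleavage of the two aryl silyl ethers, buffered with acetic acid; the terminal rings are still fully etherified, so base-induced exchange of aryl groups across the bridges is not possible at this stage.

**Step 13**
Reactants: 20 (product of step 12)
Product: 21 1-[3,5-bis{[2,6-dihydroxy-4-methoxy-3-methyl-5-(3-methylbutanoyl)phenyl]methyl}-2,4,6-trihydroxyphenyl]-3-methylbutan-1-one (target, CNP0158539.0)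
Conditions: H2 (1 atm), 10% Pd/C, EtOAc–MeOH, rt
Reagents that add atoms: none
Why: Hydrogenolysis of five aryl benzyl ethers under neutral conditions; the ortho-hydroxyaryl ketones, chelated by the freed phenols, resist reduction, and the diarylmethane links and methyl ethers are inert.

## Compound list

1 | 2,4,6-trimethoxytoluene | Cc1c(OC)cc(OC)cc1OC | starting material
2 | 2,4,6-trimethoxy-3-methylbenzaldehyde | O=Cc1c(OC)c(C)c(OC)cc1OC | intermediate
3 | 2,6-dihydroxy-4-methoxy-3-methylbenzaldehyde | O=Cc1c(O)c(C)c(OC)cc1O | intermediate
4 | 2,6-bis(benzyloxy)-4-methoxy-3-methylbenzaldehyde | O=Cc1c(OCc2ccccc2)c(C)c(OC)cc1OCc1ccccc1 | intermediate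
5 | 1,3-bis(benzyloxy)-5-methoxy-4-methyl-2-[2-(methylsulfanyl)-2-(methylsulfinyl)ethenyl]benzene (alkene geometry not controlled, racemic at sulfur) | CSC(=Cc1c(OCc2ccccc2)c(C)c(OC)cc1OCc1ccccc1)S(C)=O | intermediate
6 | ethyl [2,6-bis(benzyloxy)-4-methoxy-3-methylphenyl]acetate | CCOC(=O)Cc1c(OCc2ccccc2)c(C)c(OC)cc1OCc1ccccc1 | intermediate
7 | lithium 3-[2,6-bis(benzyloxy)-4-methoxy-3-methylphenyl]-1,1-dibromoprop-1-en-2-olate | [Li+].[O-]C(Cc1c(OCc2ccccc2)c(C)c(OC)cc1OCc1ccccc1)=C(Br)Br | intermediate (not isolated)
8 | lithium 3-[2,6-bis(benzyloxy)-4-methoxy-3-methylphenyl]prop-1-yn-1-olate | [Li+].[O-]C#CCc1c(OCc2ccccc2)c(C)c(OC)cc1OCc1ccccc1 | intermediate (not isolated)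
9 | triisopropyl({3-[2,6-bis(benzyloxy)-4-methoxy-3-methylphenyl]prop-1-yn-1-yl}oxy)silane | COc1cc(OCc2ccccc2)c(CC#CO[Si](C(C)C)(C(C)C)C(C)C)c(OCc2ccccc2)c1C | intermediate
10 | benzyl alcohol | OCc1ccccc1 | starting material
11 | trichloroethylene | ClC=C(Cl)Cl | starting material
12 | benzyl (E)-1,2-dichlorovinyl ether | Cl/C=C(/Cl)OCc1ccccc1 | intermediate
13 | isovaleraldehyde | CC(C)CC=O | starting material
14 | benzyl chloroethynyl ether | ClC#COCc1ccccc1 | intermediate (not isolated)
15 | lithium (benzyloxy)acetylide | [Li+].[C-]#COCc1ccccc1 | intermediate (not isolated)
16 | 1-(benzyloxy)-5-methylhex-1-yn-3-ol (racemic) | CC(C)CC(O)C#COCc1ccccc1 | intermediate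
17 | 1-(benzyloxy)-5-methylhex-1-yn-3-one | CC(C)CC(=O)C#COCc1ccccc1 | intermediate
18 | 1-[2-(benzyloxy)-3,5-bis{[2,6-bis(benzyloxy)-4-methoxy-3-methylphenyl]methyl}-4,6-bis(triisopropylsilyloxy)phenyl]-3-methylbutan-1-one | CC(C)CC(=O)c1c(OCc2ccccc2)c(Cc2c(OCc3ccccc3)cc(OC)c(C)c2OCc2ccccc2)c(O[Si](C(C)C)(C(C)C)C(C)C)c(Cc2c(OCc3ccccc3)cc(OC)c(C)c2OCc2ccccc2)c1O[Si](C(C)C)(C(C)C)C(C)C | intermediate
19 | 1-[2-(benzyloxy)-3,5-bis{[2,6-bis(benzyloxy)-4-methoxy-3-methyl-5-(3-methylbutanoyl)phenyl]methyl}-4,6-bis(triisopropylsilyloxy)phenyl]-3-methylbutan-1-one | CC(C)CC(=O)c1c(OCc2ccccc2)c(Cc2c(OCc3ccccc3)c(C(=O)CC(C)C)c(OC)c(C)c2OCc2ccccc2)c(O[Si](C(C)C)(C(C)C)C(C)C)c(Cc2c(OCc3ccccc3)c(C(=O)CC(C)C)c(OC)c(C)c2OCc2ccccc2)c1O[Si](C(C)C)(C(C)C)C(C)C | intermediate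
20 | 1-[2-(benzyloxy)-3,5-bis{[2,6-bis(benzyloxy)-4-methoxy-3-methyl-5-(3-methylbutanoyl)phenyl]methyl}-4,6-dihydroxyphenyl]-3-methylbutan-1-one | CC(C)CC(=O)c1c(OCc2ccccc2)c(Cc2c(OCc3ccccc3)c(C(=O)CC(C)C)c(OC)c(C)c2OCc2ccccc2)c(O)c(Cc2c(OCc3ccccc3)c(C(=O)CC(C)C)c(OC)c(C)c2OCc2ccccc2)c1O | intermediate
21 | 1-[3,5-bis{[2,6-dihydroxy-4-methoxy-3-methyl-5-(3-methylbutanoyl)phenyl]methyl}-2,4,6-trihydroxyphenyl]-3-methylbutan-1-one (CNP0158539.0) | COc1c(C)c(O)c(Cc2c(O)c(Cc3c(O)c(C)c(OC)c(C(=O)CC(C)C)c3O)c(O)c(C(=O)CC(C)C)c2O)c(O)c1C(=O)CC(C)C | target

## Step count and least certain steps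

Total step count: 13. Longest linear sequence: 10 steps (steps 1 to 6, then 10 to 13).

**Step 10 (key step, the one new method).** The most likely failures are:
- homo-oligomerisation of 9 through acid- or metal-induced ketenium formation outrunning the crossed process;
- uptake of two molecules of 17, or head-to-head coupling;
- sequestration of the cationic metal by the chelating β-alkoxy ynone;
- a slow final reductive elimination, because a hexasubstituted ring with two bulky silyl ethers is very crowded.

The fallback uses known chemistry and replaces ring construction by arylmethylation of a preformed ring B. It sets out from 4 and comes back to the route at 21. Reduction of 4 with NaBH4 (MeOH–THF, 0 °C) gives [2,6-bis(benzyloxy)-4-methoxy-3-methylphenyl]methanol F1. This highly stabilised benzylic alcohol is added slowly (2 equiv, TsOH cat., MeCN–CH2Cl2, 0 °C) to commercial 1-(2,4,6-trihydroxyphenyl)-3-methylbutan-1-one (CC(C)CC(=O)c1c(O)cc(O)cc1O), whose two free ring positions should be benzylated in a Friedel–Crafts reaction to give 1-[3,5-bis{[2,6-bis(benzyloxy)-4-methoxy-3-methylphenyl]methyl}-2,4,6-trihydroxyphenyl]-3-methylbutan-1-one F2. Acetylation (Ac2O, pyridine, DMAP) caps ring B as the triacetate F3. Acylation as in step 11 gives the bis(isovaleryl) triacetate F4. Methanolysis (K2CO3, MeOH, 0 °C) gives the ring B triol with acylated, benzyl-protected arms F5, and hydrogenolysis as in step 13 gives 21.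

**Step 6.** Enolisation of the arylacetic ester by the carbenoid may take the place of addition, since the α-protons are benzylic. Excess alkyllithium may also attack the benzyl ethers or lithiate C6 on warming. The fallback sets out from 6 and comes back at 9. Reduction with i-Bu2AlH (CH2Cl2, −78 °C) gives [2,6-bis(benzyloxy)-4-methoxy-3-methylphenyl]acetaldehyde F6. Ohira–Bestmann homologation (dimethyl (1-diazo-2-oxopropyl)phosphonate, K2CO3, MeOH) gives 1,3-bis(benzyloxy)-5-methoxy-4-methyl-2-(prop-2-yn-1-yl)benzene F7. Its lithium acetylide (n-BuLi, THF, −78 °C) is oxidised with lithium tert-butyl peroxide to the ynolate 8, which is silylated with i-Pr3SiOTf to give 9.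

**Step 11.** The second acylation may stall, because C6 is flanked by two ortho alkoxy groups. Protonation may cleave the diarylmethane links, and trifluoroacetylation may compete with isovalerylation. The fallback sets out from 18 and comes back at 19. Vilsmeier–Haack formylation (POCl3, DMF) of both C6 positions gives the dialdehyde F8. Addition of isobutylmagnesium bromide with CeCl3 (THF, −78 °C) gives the diol F9 as a mixture of diastereomers; the B5 ketone, flanked by benzyloxy and silyloxy groups, should not compete. Dess–Martin oxidation gives 19.

**Step 4.** The condensation is reversible and may be slow at an aldehyde that is hindered by two ortho benzyloxy groups and deactivated by three alkoxy donors. The fallback sets out from 4 and comes back at 9, bypassing 5 and 6. A Wittig reaction with Ph3P=CHOMe (from the phosphonium chloride and KOt-Bu, THF, 0 °C) gives 1,3-bis(benzyloxy)-5-methoxy-2-(2-methoxyethenyl)-4-methylbenzene F10 as an alkene mixture. Aqueous HCl in THF hydrolyses it to the arylacetaldehyde F6, from which the sequence described for step 6 (F7, then 8, then 9) is followed.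

## Further compounds

F1 | step 10 | [2,6-bis(benzyloxy)-4-methoxy-3-methylphenyl]methanol | OCc1c(OCc2ccccc2)c(C)c(OC)cc1OCc1ccccc1
F2 | step 10 | 1-[3,5-bis{[2,6-bis(benzyloxy)-4-methoxy-3-methylphenyl]methyl}-2,4,6-trihydroxyphenyl]-3-methylbutan-1-one | CC(C)CC(=O)c1c(O)c(Cc2c(OCc3ccccc3)cc(OC)c(C)c2OCc2ccccc2)c(O)c(Cc2c(OCc3ccccc3)cc(OC)c(C)c2OCc2ccccc2)c1O
F3 | step 10 | 2,4-bis{[2,6-bis(benzyloxy)-4-methoxy-3-methylphenyl]methyl}-6-(3-methylbutanoyl)benzene-1,3,5-triyl triacetate | CC(C)CC(=O)c1c(OC(C)=O)c(Cc2c(OCc3ccccc3)cc(OC)c(C)c2OCc2ccccc2)c(OC(C)=O)c(Cc2c(OCc3ccccc3)cc(OC)c(C)c2OCc2ccccc2)c1OC(C)=O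
F4 | step 10 | 2,4-bis{[2,6-bis(benzyloxy)-4-methoxy-3-methyl-5-(3-methylbutanoyl)phenyl]methyl}-6-(3-methylbutanoyl)benzene-1,3,5-triyl triacetate | CC(C)CC(=O)c1c(OC(C)=O)c(Cc2c(OCc3ccccc3)c(C(=O)CC(C)C)c(OC)c(C)c2OCc2ccccc2)c(OC(C)=O)c(Cc2c(OCc3ccccc3)c(C(=O)CC(C)C)c(OC)c(C)c2OCc2ccccc2)c1OC(C)=O
F5 | step 10 | 1-[3,5-bis{[2,6-bis(benzyloxy)-4-methoxy-3-methyl-5-(3-methylbutanoyl)phenyl]methyl}-2,4,6-trihydroxyphenyl]-3-methylbutan-1-one | CC(C)CC(=O)c1c(O)c(Cc2c(OCc3ccccc3)c(C(=O)CC(C)C)c(OC)c(C)c2OCc2ccccc2)c(O)c(Cc2c(OCc3ccccc3)c(C(=O)CC(C)C)c(OC)c(C)c2OCc2ccccc2)c1O
F6 | step 6 | [2,6-bis(benzyloxy)-4-methoxy-3-methylphenyl]acetaldehyde | O=CCc1c(OCc2ccccc2)c(C)c(OC)cc1OCc1ccccc1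
F7 | step 6 | 1,3-bis(benzyloxy)-5-methoxy-4-methyl-2-(prop-2-yn-1-yl)benzene | C#CCc1c(OCc2ccccc2)c(C)c(OC)cc1OCc1ccccc1
F8 | step 11 | 3,3'-{[4-(benzyloxy)-5-(3-methylbutanoyl)-2,6-bis(triisopropylsilyloxy)-1,3-phenylene]bis(methylene)}bis[2,4-bis(benzyloxy)-6-methoxy-5-methylbenzaldehyde] | CC(C)CC(=O)c1c(OCc2ccccc2)c(Cc2c(OCc3ccccc3)c(C=O)c(OC)c(C)c2OCc2ccccc2)c(O[Si](C(C)C)(C(C)C)C(C)C)c(Cc2c(OCc3ccccc3)c(C=O)c(OC)c(C)c2OCc2ccccc2)c1O[Si](C(C)C)(C(C)C)C(C)C
F9 | step 11 | 1-[2-(benzyloxy)-3,5-bis{[2,6-bis(benzyloxy)-3-(1-hydroxy-3-methylbutyl)-4-methoxy-5-methylphenyl]methyl}-4,6-bis(triisopropylsilyloxy)phenyl]-3-methylbutan-1-one (mixture of diastereomers) | CC(C)CC(=O)c1c(OCc2ccccc2)c(Cc2c(OCc3ccccc3)c(C(O)CC(C)C)c(OC)c(C)c2OCc2ccccc2)c(O[Si](C(C)C)(C(C)C)C(C)C)c(Cc2c(OCc3ccccc3)c(C(O)CC(C)C)c(OC)c(C)c2OCc2ccccc2)c1O[Si](C(C)C)(C(C)C)C(C)C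
F10 | step 4 | 1,3-bis(benzyloxy)-5-methoxy-2-(2-methoxyethenyl)-4-methylbenzene (alkene mixture) | COC=Cc1c(OCc2ccccc2)c(C)c(OC)cc1OCc1ccccc1
A1 | alternative 1 | 1-(4,6-dihydroxy-2-methoxy-3-methylphenyl)-3-methylbutan-1-one | COc1c(C)c(O)cc(O)c1C(=O)CC(C)C
A2 | alternative 1 | 1,1,3-tris(trimethylsilyloxy)penta-1,3-diene (geometry at C3=C4 not specified) | CC=C(O[Si](C)(C)C)C=C(O[Si](C)(C)C)O[Si](C)(C)C
A3 | alternative 1 | 1-methoxy-5-methylhex-1-yn-3-one | COC#CC(=O)CC(C)C
A4 | alternative 2 | penta-O-benzyl deacyl trimer with free C3 phenols | COc1cc(OCc2ccccc2)c(Cc2c(OCc3ccccc3)cc(OCc3ccccc3)c(Cc3c(O)c(C)c(OC)cc3OCc3ccccc3)c2OCc2ccccc2)c(O)c1C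
A5 | alternative 2 | 4,4'-{[2,4,6-tris(benzyloxy)-1,3-phenylene]bis(methylene)}bis[3-(benzyloxy)cyclobut-2-en-1-one] (mixture of diastereomers) | O=C1C=C(OCc2ccccc2)C1Cc1c(OCc2ccccc2)cc(OCc2ccccc2)c(CC2C(=O)C=C2OCc2ccccc2)c1OCc1ccccc1
A6 | alternative 2 | 1-methoxypropyne | COC#CC
A7 | alternative 3 | 1-[2,4-bis(benzyloxy)-6-hydroxy-5-methylphenyl]-3-methylbutan-1-one | CC(C)CC(=O)c1c(O)c(C)c(OCc2ccccc2)cc1OCc1ccccc1
A8 | alternative 3 | 3,5-bis(benzyloxy)-2-methyl-6-(trimethylsilyl)phenyl trifluoromethanesulfonate | Cc1c(OCc2ccccc2)cc(OCc2ccccc2)c([Si](C)(C)C)c1OS(=O)(=O)C(F)(F)F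
A9 | alternative 3 | isovaleric acid | CC(C)CC(=O)O
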